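Target 16 is achiral. It is cut at its two aryl ester C–O bonds into ring A acid 8 and the B–C phenol 14, whose rings B and C both come from orsellinic acid. Each ring is numbered from the carboxyl-bearing C1 to the methyl-bearing C6. Ring A's C1, C2 and C3 (carboxyl carbon, C2 oxygen, C3 methoxy) are the backbone of methyl 4-methoxyacetoacetate. Its C4, C5 and C6 (C4 oxygen, C6 methyl) are methyl crotonate. A base-mediated [3+3] Michael–Dieckmann annulation joins the two esters. It forms A-C1–C6 and A-C3–C4 in one operation and closes the carbocycle with its three oxygens already differentiated. The precursor is simply this pair of commercial esters.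

Key step: step 1

Remark: 16 has no stereocentre, so no enantiomer has to be selected; the two stereocentres of 3 and 4 are racemic and are erased in step 2.

Step 1
Reactants: 1 methyl 4-methoxyacetoacetate; 2 methyl (E)-crotonate
Product: 4 methyl (1RS,6SR)-4-hydroxy-3-methoxy-6-methyl-2-oxocyclohex-3-ene-1-carboxylate (racemic trans enol), via Michael adduct 3 (not isolated)
Conditions: NaOMe (1.1 equiv), MeOH, 0 °C → reflux; then aq. HCl, 0 °C
Reagents that add atoms: none
Why: Michael–Dieckmann (Michael–Claisen) annulation: methoxide forms the doubly stabilised C2 enolate of 1, which adds to the β-carbon of 2 (bond A-C1–C6, adduct 3); after proton exchange the methoxymethylene enolate attacks the former crotonate ester and expels methoxide (bond A-C3–C4). The closest known reaction is the acetoacetate/crotonate synthesis of dihydroorsellinates, here extended by a 4-methoxy group, and matching methyl esters with methoxide in methanol makes any transesterification degenerate. The ring closes in a 6-(enolendo)-exo-trig mode, and the reversible sequence is drawn forward because the cyclic β-diketone is removed as its sodium enolate, which also shields the ring against retro-Claisen opening. The two new stereocentres (C1 and C6) arise as a racemate, the trans relation being set by equilibration through the enolisable C1; neither is needed, since aromatisation removes both. Only site selectivity is required: the order of acidity places the Michael bond at C2 of 1, and in 3 the methoxymethylene carbon is the only nucleophilic site that can reach an ester through a six-membered transition state, every alternative closure being four-membered.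

Step 2
Reactants: 4 methyl (1RS,6SR)-4-hydroxy-3-methoxy-6-methyl-2-oxocyclohex-3-ene-1-carboxylate
Product: 5 methyl 2,4-dihydroxy-3-methoxy-6-methylbenzoate
Conditions: I2 (10 mol%), DMSO, 80 °C
Reagents that add atoms: none
Why: Iodine/DMSO dehydrogenative aromatisation: iodination of the β-diketone enol, loss of HI and tautomerisation should give the resorcinol, with DMSO re-oxidising HI to iodine and the gain of aromaticity as driving force.

Step 3
Reactants: 5 methyl 2,4-dihydroxy-3-methoxy-6-methylbenzoate
Product: 6 methyl 4-(benzyloxy)-2-hydroxy-3-methoxy-6-methylbenzoate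
Conditions: BnBr (1.05 equiv), K2CO3 (1.1 equiv), acetone, reflux
Reagents that add atoms: benzyl bromide, BrCc1ccccc1
Why: Williamson etherification: the C4 hydroxyl (para to the ester, not hydrogen-bonded) is the more acidic and accessible one, whereas the C2 hydroxyl is held in a chelate to the ester carbonyl and should stay free with one equivalent of halide under mild base.

Step 4
Reactants: 6 methyl 4-(benzyloxy)-2-hydroxy-3-methoxy-6-methylbenzoate
Product: 7 methyl 4-(benzyloxy)-2,3-dimethoxy-6-methylbenzoate
Conditions: MeI (3 equiv), K2CO3 (2 equiv), DMF, 50 °C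
Reagents that add atoms: iodomethane, CI
Why: Williamson methylation under more forcing conditions: with C4 capped, excess iodomethane in a dipolar aprotic solvent should alkylate the chelated C2 phenoxide, the only nucleophile left.

Step 5
Reactants: 7 methyl 4-(benzyloxy)-2,3-dimethoxy-6-methylbenzoate
Product: 8 4-(benzyloxy)-2,3-dimethoxy-6-methylbenzoic acid
Conditions: KOH (5 equiv), DMSO–H2O (4:1), 90 °C; then 1 M HCl, 0 °C
Reagents that add atoms: potassium hydroxide, [K+].[OH-]
Why: Saponification of a di-ortho-substituted benzoate: poorly solvated hydroxide in aqueous DMSO should overcome the steric shielding (attack at the acyl carbon or at the ester methyl leads to the same carboxylate), while the aryl methyl and benzyl ethers are inert to base.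

Step 6
Reactants: 9 orsellinic acid (2,4-dihydroxy-6-methylbenzoic acid)
Product: 10 benzyl orsellinate (benzyl 2,4-dihydroxy-6-methylbenzoate)
Conditions: BnBr (1.05 equiv), KHCO3 (1.1 equiv), DMF, rt
Reagents that add atoms: benzyl bromide, BrCc1ccccc1
Why: Carboxylate O-alkylation: hydrogencarbonate deprotonates only the carboxylic acid, so the benzyl group should enter at the carboxylate and leave both phenols free.

Step 7
Reactants: 9 orsellinic acid
Product: 12 4-(tert-butyldimethylsilyloxy)-2-hydroxy-6-methylbenzoic acid, via bis-silylated orsellinate 11 (not isolated)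
Conditions: TBSCl (2.2 equiv), imidazole (4.5 equiv), DMF, 0 °C → rt; then AcOH–THF–H2O (3:1:1), rt
Reagents that add atoms: tert-butyldimethylsilyl chloride, CC(C)(C)[Si](C)(C)Cl
Why: Silylation followed by selective solvolysis: TBSCl caps the carboxyl group and the unchelated C4 hydroxyl while the chelated C2 hydroxyl is left, and the much more labile silyl ester should be hydrolysed by aqueous acetic acid without loss of the aryl silyl ether.

Step 8
Reactants: 12 4-(tert-butyldimethylsilyloxy)-2-hydroxy-6-methylbenzoic acid; 10 benzyl orsellinate
Product: 13 benzyl 4-{[4-(tert-butyldimethylsilyloxy)-2-hydroxy-6-methylbenzoyl]oxy}-2-hydroxy-6-methylbenzoate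
Conditions: DCC (1.1 equiv), DMAP (0.1 equiv), CH2Cl2, 0 °C → rt
Reagents that add atoms: none
Why: Steglich-type carbodiimide esterification, the standard depside coupling: the free C4 hydroxyl of 10 should be acylated by activated 12, while the chelated ortho-hydroxyls of both partners are too poorly nucleophilic to compete.

Step 9
Reactants: 13 benzyl 4-{[4-(tert-butyldimethylsilyloxy)-2-hydroxy-6-methylbenzoyl]oxy}-2-hydroxy-6-methylbenzoate
Product: 14 benzyl 4-[(2,4-dihydroxy-6-methylbenzoyl)oxy]-2-hydroxy-6-methylbenzoate (benzyl lecanorate)
Conditions: TBAF (1.1 equiv), AcOH (1.2 equiv), THF, 0 °C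
Reagents that add atoms: none
Why: Fluoride-mediated cleavage of an aryl silyl ether, buffered with acetic acid so that the liberated phenoxide is protonated before it can attack the depside or benzyl ester.

Step 10
Reactants: 8 4-(benzyloxy)-2,3-dimethoxy-6-methylbenzoic acid; 14 benzyl lecanorate
Product: 15 benzyl 4-({4-[(4-benzyloxy-2,3-dimethoxy-6-methylbenzoyl)oxy]-2-hydroxy-6-methylbenzoyl}oxy)-2-hydroxy-6-methylbenzoate
Conditions: TFAA (3 equiv), toluene, rt; aq. NaHCO3 work-up
Reagents that add atoms: none
Why: Depside esterification through the mixed trifluoroacetic anhydride: the electron-rich, di-ortho-substituted acid 8 forms an acylium-like mixed anhydride that should acylate the only unchelated phenol of 14 (B-ring C4–OH), the two chelated hydroxyls remaining free.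

Step 11
Reactants: 15 benzyl 4-({4-[(4-benzyloxy-2,3-dimethoxy-6-methylbenzoyl)oxy]-2-hydroxy-6-methylbenzoyl}oxy)-2-hydroxy-6-methylbenzoate
Product: 16 4-({4-[(4-hydroxy-2,3-dimethoxy-6-methylbenzoyl)oxy]-2-hydroxy-6-methylbenzoyl}oxy)-2-hydroxy-6-methylbenzoic acid (target)
Conditions: H2 (1 atm), 10% Pd/C, EtOAc, rt
Reagents that add atoms: none
Why: Catalytic hydrogenolysis: the benzyl ether on ring A and the benzyl ester on ring C should both be cleaved over Pd/C under neutral conditions that leave the two aryl ester links and the methyl ethers intact.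

Compound list
1 | methyl 4-methoxyacetoacetate (methyl 4-methoxy-3-oxobutanoate) | COCC(=O)CC(=O)OC | starting material
2 | methyl (E)-crotonate | C/C=C/C(=O)OC | starting material
3 | dimethyl 2-(methoxyacetyl)-3-methylpentanedioate (Michael adduct, racemic mixture of diastereomers, not isolated) | COCC(=O)C(C(=O)OC)C(C)CC(=O)OC | intermediate
4 | methyl (1RS,6SR)-4-hydroxy-3-methoxy-6-methyl-2-oxocyclohex-3-ene-1-carboxylate (racemic, trans, enol form; one enantiomer drawn) | COC(=O)[C@H]1[C@H](C)CC(O)=C(OC)C1=O | intermediate
5 | methyl 2,4-dihydroxy-3-methoxy-6-methylbenzoate | COC(=O)c1c(C)cc(O)c(OC)c1O | intermediate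
6 | methyl 4-(benzyloxy)-2-hydroxy-3-methoxy-6-methylbenzoate | COC(=O)c1c(C)cc(OCc2ccccc2)c(OC)c1O | intermediate
7 | methyl 4-(benzyloxy)-2,3-dimethoxy-6-methylbenzoate | COC(=O)c1c(C)cc(OCc2ccccc2)c(OC)c1OC | intermediate
8 | 4-(benzyloxy)-2,3-dimethoxy-6-methylbenzoic acid | COc1c(OCc2ccccc2)cc(C)c(C(=O)O)c1OC | intermediate
9 | orsellinic acid (2,4-dihydroxy-6-methylbenzoic acid) | Cc1cc(O)cc(O)c1C(=O)O | starting material
10 | benzyl orsellinate (benzyl 2,4-dihydroxy-6-methylbenzoate) | Cc1cc(O)cc(O)c1C(=O)OCc1ccccc1 | intermediate
11 | tert-butyldimethylsilyl 4-(tert-butyldimethylsilyloxy)-2-hydroxy-6-methylbenzoate (not isolated) | Cc1cc(O[Si](C)(C)C(C)(C)C)cc(O)c1C(=O)O[Si](C)(C)C(C)(C)C | intermediate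
12 | 4-(tert-butyldimethylsilyloxy)-2-hydroxy-6-methylbenzoic acid | Cc1cc(O[Si](C)(C)C(C)(C)C)cc(O)c1C(=O)O | intermediate
13 | benzyl 4-{[4-(tert-butyldimethylsilyloxy)-2-hydroxy-6-methylbenzoyl]oxy}-2-hydroxy-6-methylbenzoate | Cc1cc(O[Si](C)(C)C(C)(C)C)cc(O)c1C(=O)Oc1cc(C)c(C(=O)OCc2ccccc2)c(O)c1 | intermediate
14 | benzyl 4-[(2,4-dihydroxy-6-methylbenzoyl)oxy]-2-hydroxy-6-methylbenzoate (benzyl lecanorate) | Cc1cc(O)cc(O)c1C(=O)Oc1cc(C)c(C(=O)OCc2ccccc2)c(O)c1 | intermediate
15 | benzyl 4-({4-[(4-benzyloxy-2,3-dimethoxy-6-methylbenzoyl)oxy]-2-hydroxy-6-methylbenzoyl}oxy)-2-hydroxy-6-methylbenzoate | COc1c(OCc2ccccc2)cc(C)c(C(=O)Oc2cc(C)c(C(=O)Oc3cc(C)c(C(=O)OCc4ccccc4)c(O)c3)c(O)c2)c1OC | intermediate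
16 | 4-({4-[(4-hydroxy-2,3-dimethoxy-6-methylbenzoyl)oxy]-2-hydroxy-6-methylbenzoyl}oxy)-2-hydroxy-6-methylbenzoic acid (CNP0319613.0, achiral) | COc1c(O)cc(C)c(C(=O)Oc2cc(C)c(C(=O)Oc3cc(C)c(C(=O)O)c(O)c3)c(O)c2)c1OC | target

Total step count: 11. Longest linear sequence: 7 steps (steps 1, 2, 3, 4, 5, 10, 11); the B–C branch (steps 6–9) joins at step 10.

Steps most likely to fail

Step 1 (Michael–Dieckmann annulation). The conjugate addition to the weakly electrophilic crotonate may be outpaced by methoxide-induced retro-Claisen loss of the methoxyacetyl group or by self-condensation of the keto ester. Ring closure through the less acidic methoxymethylene position would then have no substrate. The fallback reverses donor and acceptor and makes the two bonds in separate operations. It sets out from 1. Knoevenagel condensation with acetaldehyde (TiCl4, pyridine, THF, 0 °C) should give methyl 2-(methoxyacetyl)but-2-enoate F1 as an E/Z mixture. Mukaiyama–Michael addition of commercial 1-(tert-butyldimethylsilyloxy)-1-methoxyethene to this doubly activated alkene (TiCl4, CH2Cl2, −78 °C, aqueous work-up) should then deliver the adduct under non-basic conditions. The fallback comes back to the route at 3, now isolated. It is closed to 4 in a separate Dieckmann step (NaOMe, MeOH, reflux, or through its dianion made with NaH then LDA in THF, which deprotonates the methoxymethylene position kinetically).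

Step 2 (aromatisation). The iodine/DMSO system may iodinate the electron-rich ring at C5, or the dehydrogenation may stall at partial conversion. The fallback is the classical halogenative aromatisation followed by reductive dehalogenation. It sets out from 4. Bromine (2 equiv) in acetic acid at rt should brominate the enol, eliminate HBr and brominate the only free ring position, giving methyl 5-bromo-2,4-dihydroxy-3-methoxy-6-methylbenzoate F2. Hydrogenolysis of the C–Br bond (H2, Pd/C, NaOAc, MeOH, rt) then comes back to the route at 5.

Step 8 (B–C depside coupling). The carbodiimide-activated salicylic acid 12 may acylate the ortho-hydroxyl of a second molecule or rearrange to the N-acylurea before it is captured by 10, and the silyl ether may be lost on the way. The fallback uses a B-ring acid without any free hydroxyl, coupled by the mixed-anhydride method. It sets out from 9. Exhaustive allylation (allyl bromide, K2CO3, DMF, 60 °C) should give allyl 2,4-bis(allyloxy)-6-methylbenzoate F3. Saponification (KOH, DMSO–H2O, 90 °C) should give 2,4-bis(allyloxy)-6-methylbenzoic acid F4. Coupling with 10 (TFAA, toluene, rt) should give benzyl 4-{[2,4-bis(allyloxy)-6-methylbenzoyl]oxy}-2-hydroxy-6-methylbenzoate F5. Palladium-catalysed allyl transfer (Pd(PPh3)4, morpholine, THF, rt) removes both allyl ethers without touching the benzyl ester and comes back to the route at 14.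

Further compounds
F1 | step 1 | methyl 2-(methoxyacetyl)but-2-enoate (E/Z mixture) | COCC(=O)C(=CC)C(=O)OC
F2 | step 2 | methyl 5-bromo-2,4-dihydroxy-3-methoxy-6-methylbenzoate | COC(=O)c1c(C)c(Br)c(O)c(OC)c1O
F3 | step 8 | allyl 2,4-bis(allyloxy)-6-methylbenzoate | C=CCOC(=O)c1c(C)cc(OCC=C)cc1OCC=C
F4 | step 8 | 2,4-bis(allyloxy)-6-methylbenzoic acid | OC(=O)c1c(C)cc(OCC=C)cc1OCC=C
F5 | step 8 | benzyl 4-{[2,4-bis(allyloxy)-6-methylbenzoyl]oxy}-2-hydroxy-6-methylbenzoate | C=CCOc1cc(C)c(C(=O)Oc2cc(C)c(C(=O)OCc3ccccc3)c(O)c2)c(OCC=C)c1
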